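**Retrosynthetic overview**

- Feature: the carbocycle C4a–C5–C6–C7–C8–C8a of the tetrahydroisoquinoline has only C7 unsubstituted. C5 holds the naphthyl axis, C6 and C8 hold OMe, and C4a/C8a are shared with the nitrogen ring. It therefore divides into three C2 units: C4a≡C5 (naphthylalkyne), C6≡C7 (methoxyethyne) and C8≡C8a (tethered ynol ether).
- Key disconnection: a rhodium-catalysed [2+2+2] union of an N-tosyl 1,7-diyne with methoxyethyne makes C4a–C8a, C5–C6 and C7–C8. The nitrogen ring, the benzene ring and the biaryl axis arise together, and only detosylation follows.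
- Diyne: C3 comes from (S)-alaninol (tosylaziridine opened by acetylide at C4). C1 comes from methyl (R)-lactate (Mitsunobu inversion at a non-ionising α-ester carbon). The naphthyl group is attached by Sonogashira coupling.
- No substitution at C1 is run on a methoxyalkynyl carbinol, because it would ionise to an alkoxyallenyl cation and lose configuration. The ynol ether is therefore unmasked last, from the lactate carboxyl carbon (Weinreb amide, methoxymethyl ketone, Z-enol triflate, elimination).
- Ring order: first the second naphthalene ring (aryne acyl-alkylation, then aldol), then the benzene ring and the nitrogen ring together in the key step.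

Key step: step 14

Assumption: the SMILES fixes C1 (S) and C3 (S) but leaves the C5–C1' axis open. Either atropisomer or their mixture therefore answers the structure, and the ligand antipode is a free choice.

**Step 1**
Reactants: 1 3-methoxy-2-(trimethylsilyl)phenyl trifluoromethanesulfonate; 2 pentane-2,4-dione
Product: 4 1-(2-acetyl-3-methoxyphenyl)propan-2-one, via 3-methoxybenzyne 3 (not isolated)
Conditions: CsF (2.5 equiv), MeCN, 80 °C
Reagents that add atoms: none
Why: Aryne acyl-alkylation (formal insertion of an aryne into the C–C bond of a 1,3-diketone): fluoride unmasks 3, the enolate carbon adds to the aryne carbon remote from OMe because the aryl anion then sits next to the inductively stabilising oxygen, and this anion takes over one acetyl group, so acetyl ends ortho to OMe with the acetonyl group beside it.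

**Step 2**
Reactants: 4 1-(2-acetyl-3-methoxyphenyl)propan-2-one
Product: 5 8-methoxy-3-methylnaphthalen-1-ol
Conditions: KOH, MeOH, 65 °C; then aq HCl
Reagents that add atoms: none
Why: Intramolecular aldol condensation followed by tautomerisation to the arene: the enolate of the aryl methyl ketone attacks the more electrophilic, unshielded aliphatic ketone in a six-membered closure, the doubly ortho-flanked aryl ketone being a poor acceptor, and base is used because acid would turn the 1,5-diketone into a benzopyrylium salt.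

**Step 3**
Reactants: 5 8-methoxy-3-methylnaphthalen-1-ol
Product: 6 1,8-dimethoxy-3-methylnaphthalene
Conditions: MeI, K2CO3, acetone, 56 °C
Reagents that add atoms: iodomethane, CI
Why: Williamson O-methylation of the naphthoxide, which on heating overrides the hydrogen bond to the peri methoxy group.

**Step 4**
Reactants: 6 1,8-dimethoxy-3-methylnaphthalene
Product: 7 1-iodo-4,5-dimethoxy-2-methylnaphthalene
Conditions: NIS (1.0 equiv), CF3CO2H (cat.), MeCN, 0 °C to rt, dark
Reagents that add atoms: N-iodosuccinimide, O=C1CCC(=O)N1I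
Why: Electrophilic aromatic iodination with acid-activated NIS should go to C4 of 6, the α-position that is para to the C1 methoxy group and ortho to the methyl group and so lies in the more activated ring.

**Step 5**
Reactants: 8 (S)-2-aminopropan-1-ol
Product: 10 (2S)-2-methyl-1-(4-methylbenzenesulfonyl)aziridine, via bis-tosylate 9 (not isolated)
Conditions: TsCl (2.2 equiv), KOH, CH2Cl2/H2O, rt
Reagents that add atoms: 4-methylbenzenesulfonyl chloride, Cc1ccc(S(=O)(=O)Cl)cc1
Why: Wenker-type aziridine synthesis: N- and O-sulfonylation give 9, whose sulfonamide anion displaces the primary tosylate in a 3-exo-tet SN2 closure, and the S configuration of 8 is kept because no bond at the stereocentre is broken.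

**Step 6**
Reactants: 10 (2S)-2-methyl-1-(4-methylbenzenesulfonyl)aziridine
Product: 11 4-methyl-N-[(2S)-pent-4-yn-2-yl]benzenesulfonamide
Conditions: LiC≡CH·H2NCH2CH2NH2, DMSO, rt; then H2O
Reagents that add atoms: lithium acetylide ethylenediamine complex, [Li]C#C.NCCN
Why: SN2 ring opening of an N-sulfonyl-activated aziridine by an acetylide at the unsubstituted CH2 (future C4), which leaves the C–N stereocentre (future C3, S) untouched.

**Step 7**
Reactants: 11 4-methyl-N-[(2S)-pent-4-yn-2-yl]benzenesulfonamide; 12 methyl (2R)-2-hydroxypropanoate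
Product: 13 methyl (2S)-2-{(4-methylbenzenesulfonyl)[(2S)-pent-4-yn-2-yl]amino}propanoate
Conditions: PBu3, TMAD (N,N,N',N'-tetramethylazodicarboxamide), toluene, 0 °C to rt
Reagents that add atoms: none
Why: Mitsunobu reaction in its azodicarboxamide/trialkylphosphine variant, chosen because an N-alkyl tosylamide is only weakly acidic: the α-ester carbon of the activated lactate is an SN2-active, non-ionising secondary centre, so nitrogen should attack with clean inversion and the R carbon of 12 becomes the S-configured future C1 while C3 is untouched.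

**Step 8**
Reactants: 7 1-iodo-4,5-dimethoxy-2-methylnaphthalene; 13 methyl (2S)-2-{(4-methylbenzenesulfonyl)[(2S)-pent-4-yn-2-yl]amino}propanoate
Product: 14 methyl (2S)-2-{[(2S)-5-(4,5-dimethoxy-2-methylnaphthalen-1-yl)pent-4-yn-2-yl](4-methylbenzenesulfonyl)amino}propanoate
Conditions: PdCl2(PPh3)2 (5 mol %), CuI (10 mol %), Et3N/THF, 50 °C
Reagents that add atoms: none
Why: Sonogashira coupling of a terminal alkyne with an aryl iodide; an ortho-methyl, peri-flanked 1-iodonaphthalene still adds oxidatively to zerovalent palladium on gentle heating, and the fully substituted sulfonamide cannot cyclise onto the alkyne.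

**Step 9**
Reactants: 14 methyl (2S)-2-{[(2S)-5-(4,5-dimethoxy-2-methylnaphthalen-1-yl)pent-4-yn-2-yl](4-methylbenzenesulfonyl)amino}propanoate
Product: 15 (2S)-2-{[(2S)-5-(4,5-dimethoxy-2-methylnaphthalen-1-yl)pent-4-yn-2-yl](4-methylbenzenesulfonyl)amino}-N-methoxy-N-methylpropanamide
Conditions: MeNH(OMe)·HCl, i-PrMgCl, THF, −20 to 0 °C
Reagents that add atoms: N,O-dimethylhydroxylamine hydrochloride, CNOC.Cl
Why: Ester aminolysis by the magnesium amide of N,O-dimethylhydroxylamine (Weinreb amide formation), a low-temperature method used on α-amino esters without loss of configuration at the α-carbon.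

**Step 10**
Reactants: 15 (2S)-2-{[(2S)-5-(4,5-dimethoxy-2-methylnaphthalen-1-yl)pent-4-yn-2-yl](4-methylbenzenesulfonyl)amino}-N-methoxy-N-methylpropanamide
Product: 16 N-[(2S)-5-(4,5-dimethoxy-2-methylnaphthalen-1-yl)pent-4-yn-2-yl]-N-[(2S)-4-methoxy-3-oxobutan-2-yl]-4-methylbenzenesulfonamide
Conditions: Bu3SnCH2OMe, n-BuLi, THF, −78 °C; then 15, −78 °C; then AcOH, −78 °C
Reagents that add atoms: tributyl(methoxymethyl)stannane, CCCC[Sn](CCCC)(CCCC)COC
Why: Weinreb ketone synthesis with methoxymethyllithium made by tin–lithium exchange: the N-methoxy amide stops at mono-addition, and the cold acetic acid quench should keep the α-amino ketone from epimerising at C1.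

**Step 11**
Reactants: 16 N-[(2S)-5-(4,5-dimethoxy-2-methylnaphthalen-1-yl)pent-4-yn-2-yl]-N-[(2S)-4-methoxy-3-oxobutan-2-yl]-4-methylbenzenesulfonamide
Product: 18 (1Z,3S)-3-{[(2S)-5-(4,5-dimethoxy-2-methylnaphthalen-1-yl)pent-4-yn-2-yl](4-methylbenzenesulfonyl)amino}-1-methoxybut-1-en-2-yl trifluoromethanesulfonate, via lithium Z-enolate 17 (not isolated)
Conditions: LiN(SiMe3)2, THF, −78 °C; PhNTf2, −78 to 0 °C
Reagents that add atoms: N-phenylbis(trifluoromethanesulfonimide), O=S(=O)(N(c1ccccc1)S(=O)(=O)C(F)(F)F)C(F)(F)F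
Why: Kinetic enolisation and O-sulfonylation: the hindered base takes a proton from the accessible CH2OMe group and not the shielded tertiary C1–H, chelation of lithium by the methoxy oxygen fixes the Z-enolate 17, and the triflimide traps it on oxygen.

**Step 12**
Reactants: 18 (1Z,3S)-3-{[(2S)-5-(4,5-dimethoxy-2-methylnaphthalen-1-yl)pent-4-yn-2-yl](4-methylbenzenesulfonyl)amino}-1-methoxybut-1-en-2-yl trifluoromethanesulfonate
Product: 19 N-[(2S)-5-(4,5-dimethoxy-2-methylnaphthalen-1-yl)pent-4-yn-2-yl]-N-[(2S)-4-methoxybut-3-yn-2-yl]-4-methylbenzenesulfonamide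
Conditions: KOt-Bu (2.5 equiv), THF, −78 °C; chromatography on Et3N-deactivated silica
Reagents that add atoms: none
Why: Base-induced anti E2 elimination from a Z-configured β-alkoxy enol triflate, the second half of the known two-step conversion of α-alkoxy ketones into alkynyl ethers: C8–H stands anti to the triflate, so elimination should be fast at −78 °C and C1–H and the propargylic C4–H2 should be left alone.

**Step 13**
Reactants: 20 2-chloro-1,1-dimethoxyethane
Product: 23 methoxyethyne, via 1-chloro-2-methoxyethene 21 (not isolated), via sodium methoxyacetylide 22 (not isolated)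
Conditions: NaNH2 (3.3 equiv), liq. NH3, −33 °C; then H2O; distilled into cold CH2Cl2 and dried over molecular sieves
Reagents that add atoms: none
Why: Classical twofold base-induced elimination from an α-chloro acetal (methanol first, then hydrogen chloride), the third equivalent of amide storing the volatile product as its acetylide 22 until the aqueous quench.

**Step 14**
Reactants: 19 N-[(2S)-5-(4,5-dimethoxy-2-methylnaphthalen-1-yl)pent-4-yn-2-yl]-N-[(2S)-4-methoxybut-3-yn-2-yl]-4-methylbenzenesulfonamide; 23 methoxyethyne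
Product: 24 (1S,3S)-5-(4,5-dimethoxy-2-methylnaphthalen-1-yl)-6,8-dimethoxy-1,3-dimethyl-2-(4-methylbenzenesulfonyl)-1,2,3,4-tetrahydroisoquinoline
Conditions: [Rh(cod)2]BF4 (10 mol %), (R)-H8-BINAP (10 mol %), pre-activated with H2 (1 atm) then Ar, CH2Cl2, 4 Å molecular sieves, rt; 23 (5 equiv, cold CH2Cl2 solution) by syringe pump
Reagents that add atoms: none
Why: The cationic monovalent rhodium bisphosphine complex binds both alkynes of 19 and couples them oxidatively to a trivalent rhodacyclopentadiene, which forms C4a–C8a and so closes the six-membered nitrogen ring by metallacycle formation across the four-atom tether C4–C3–N–C1; 23 then inserts into a Rh–C bond and reductive elimination completes C7–C8 and C5–C6, closing the benzene ring in the [2+2+2] cycloaddition mode. The closest known reaction type is the cationic rhodium/biaryl bisphosphine crossed cyclotrimerisation of sulfonamide-tethered diynes with terminal monoalkynes, which is documented for alkoxyalkynes, for 1,7-diynes and for ortho-substituted 1-naphthylalkynes that give hindered biaryls. No carbon stereocentre is created: C1 and C3 are spectators under these neutral aprotic conditions, and the only new stereo element, the C5–C1' axis, is set as the arene forms under the chiral ligand, matched or mismatched with C1 and C3. The step needs orientational selectivity for 23 (CH terminus to C8, oxygen-bearing carbon to C5) and cross-reaction in preference to self-trimerisation of 23. Two features of 19 should secure the orientation: the perpendicular 2-methylnaphthyl group screens the Rh–C5 bond, so C–C bond formation begins at the open Rh–C8 side with the unsubstituted terminus of 23, and the nucleophilic CH carbon of 23 is polarity-matched with the electrophilic oxygen-bearing C8, a head-to-tail pairing of two ynol ethers that writes the 1,3-dimethoxy pattern. Slow addition of excess 23 and the two α-methyl groups, which fold the tether, should favour the cross-reaction.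

**Step 15**
Reactants: 24 (1S,3S)-5-(4,5-dimethoxy-2-methylnaphthalen-1-yl)-6,8-dimethoxy-1,3-dimethyl-2-(4-methylbenzenesulfonyl)-1,2,3,4-tetrahydroisoquinoline
Product: 25 (1S,3S)-5-(4,5-dimethoxy-2-methylnaphthalen-1-yl)-6,8-dimethoxy-1,3-dimethyl-1,2,3,4-tetrahydroisoquinoline
Conditions: NaC10H8 (sodium naphthalenide, stock solution), DME, −78 °C; then H2O
Reagents that add atoms: none
Why: Reductive N–S cleavage of an arenesulfonamide by single-electron transfer from an arene radical anion: the tosyl group accepts electrons more readily than the electron-rich dimethoxynaphthalene or the aryl ethers, no bond at C1 or C3 is touched, and a minor atropisomer can be removed by chromatography here or at 24 if a single axis is wanted.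

**Compound list**

1 | 3-methoxy-2-(trimethylsilyl)phenyl trifluoromethanesulfonate | COc1cccc(OS(=O)(=O)C(F)(F)F)c1[Si](C)(C)C | starting material
2 | pentane-2,4-dione | CC(=O)CC(C)=O | starting material
3 | 3-methoxybenzyne | COC1=CC=CC#C1 | intermediate
4 | 1-(2-acetyl-3-methoxyphenyl)propan-2-one | COc1cccc(CC(C)=O)c1C(C)=O | intermediate
5 | 8-methoxy-3-methylnaphthalen-1-ol | Cc1cc(O)c2c(OC)cccc2c1 | intermediate
6 | 1,8-dimethoxy-3-methylnaphthalene | Cc1cc(OC)c2c(OC)cccc2c1 | intermediate
7 | 1-iodo-4,5-dimethoxy-2-methylnaphthalene | Cc1cc(OC)c2c(OC)cccc2c1I | intermediate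
8 | (S)-2-aminopropan-1-ol | C[C@H](N)CO | starting material
9 | (2S)-2-(4-methylbenzenesulfonamido)propyl 4-methylbenzenesulfonate | C[C@H](NS(=O)(=O)c1ccc(C)cc1)COS(=O)(=O)c1ccc(C)cc1 | intermediate
10 | (2S)-2-methyl-1-(4-methylbenzenesulfonyl)aziridine | C[C@H]1CN1S(=O)(=O)c1ccc(C)cc1 | intermediate
11 | 4-methyl-N-[(2S)-pent-4-yn-2-yl]benzenesulfonamide | C#CC[C@H](C)NS(=O)(=O)c1ccc(C)cc1 | intermediate
12 | methyl (2R)-2-hydroxypropanoate | C[C@@H](O)C(=O)OC | starting material
13 | methyl (2S)-2-{(4-methylbenzenesulfonyl)[(2S)-pent-4-yn-2-yl]amino}propanoate | C#CC[C@H](C)N(S(=O)(=O)c1ccc(C)cc1)[C@H](C(=O)OC)C | intermediate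
14 | methyl (2S)-2-{[(2S)-5-(4,5-dimethoxy-2-methylnaphthalen-1-yl)pent-4-yn-2-yl](4-methylbenzenesulfonyl)amino}propanoate | Cc1cc(OC)c2c(OC)cccc2c1C#CC[C@H](C)N(S(=O)(=O)c1ccc(C)cc1)[C@H](C(=O)OC)C | intermediate
15 | (2S)-2-{[(2S)-5-(4,5-dimethoxy-2-methylnaphthalen-1-yl)pent-4-yn-2-yl](4-methylbenzenesulfonyl)amino}-N-methoxy-N-methylpropanamide | Cc1cc(OC)c2c(OC)cccc2c1C#CC[C@H](C)N(S(=O)(=O)c1ccc(C)cc1)[C@H](C(=O)N(C)OC)C | intermediate
16 | N-[(2S)-5-(4,5-dimethoxy-2-methylnaphthalen-1-yl)pent-4-yn-2-yl]-N-[(2S)-4-methoxy-3-oxobutan-2-yl]-4-methylbenzenesulfonamide | Cc1cc(OC)c2c(OC)cccc2c1C#CC[C@H](C)N(S(=O)(=O)c1ccc(C)cc1)[C@H](C(=O)COC)C | intermediate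
17 | lithium (Z)-enolate of 16 (O–Li cis to OMe) | Cc1cc(OC)c2c(OC)cccc2c1C#CC[C@H](C)N(S(=O)(=O)c1ccc(C)cc1)[C@H](/C(O[Li])=C/OC)C | intermediate
18 | (1Z,3S)-3-{[(2S)-5-(4,5-dimethoxy-2-methylnaphthalen-1-yl)pent-4-yn-2-yl](4-methylbenzenesulfonyl)amino}-1-methoxybut-1-en-2-yl trifluoromethanesulfonate | Cc1cc(OC)c2c(OC)cccc2c1C#CC[C@H](C)N(S(=O)(=O)c1ccc(C)cc1)[C@H](/C(OS(=O)(=O)C(F)(F)F)=C/OC)C | intermediate
19 | N-[(2S)-5-(4,5-dimethoxy-2-methylnaphthalen-1-yl)pent-4-yn-2-yl]-N-[(2S)-4-methoxybut-3-yn-2-yl]-4-methylbenzenesulfonamide | Cc1cc(OC)c2c(OC)cccc2c1C#CC[C@H](C)N(S(=O)(=O)c1ccc(C)cc1)[C@H](C#COC)C | intermediate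
20 | 2-chloro-1,1-dimethoxyethane (chloroacetaldehyde dimethyl acetal) | COC(CCl)OC | starting material
21 | 1-chloro-2-methoxyethene | COC=CCl | intermediate
22 | sodium methoxyacetylide | [Na+].[C-]#COC | intermediate
23 | methoxyethyne | C#COC | intermediate
24 | (1S,3S)-5-(4,5-dimethoxy-2-methylnaphthalen-1-yl)-6,8-dimethoxy-1,3-dimethyl-2-(4-methylbenzenesulfonyl)-1,2,3,4-tetrahydroisoquinoline | COc1cc(OC)c2c(c1-c1c(C)cc(OC)c3c(OC)cccc13)C[C@H](C)N(S(=O)(=O)c1ccc(C)cc1)[C@H]2C | intermediate
25 | (1S,3S)-5-(4,5-dimethoxy-2-methylnaphthalen-1-yl)-6,8-dimethoxy-1,3-dimethyl-1,2,3,4-tetrahydroisoquinoline | COc1cc(OC)c2c(c1-c1c(C)cc(OC)c3c(OC)cccc13)C[C@H](C)N[C@H]2C | target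

**Totals**

Total step count: 15.
Longest linear sequence: 11 steps (1–4, 8–12, 14, 15).

**Steps most likely to fail**

**Step 14.**
- Methoxyethyne may insert in the reversed orientation.
- The very reactive terminal ynol ether may self-trimerise or oligomerise faster than it crosses.
- Oxidative cyclisation of the hindered 1,7-diyne may be too slow.

The fallback sets out from 10 and 7 and comes back at 24. It makes the biaryl bond by Suzuki coupling on a preformed isoquinoline.
- Aziridine 10 is opened with 3,5-dimethoxyphenylmagnesium bromide (CuI cat., THF) to N-[(2S)-1-(3,5-dimethoxyphenyl)propan-2-yl]-4-methylbenzenesulfonamide F1.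
- NaC10H8 frees (2S)-1-(3,5-dimethoxyphenyl)propan-2-amine F2, and Ac2O gives N-[(2S)-1-(3,5-dimethoxyphenyl)propan-2-yl]acetamide F3.
- Bischler–Napieralski cyclisation (POCl3, MeCN, reflux), para to one methoxy group and ortho to the other, gives (3S)-6,8-dimethoxy-1,3-dimethyl-3,4-dihydroisoquinoline F4.
- The known trans-selective reduction with LiAlH4/AlMe3 gives (1S,3S)-6,8-dimethoxy-1,3-dimethyl-1,2,3,4-tetrahydroisoquinoline F5.
- TsCl/pyridine gives (1S,3S)-6,8-dimethoxy-1,3-dimethyl-2-(4-methylbenzenesulfonyl)-1,2,3,4-tetrahydroisoquinoline F6.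
- NBS brominates the position ortho/para to the two methoxy groups to give (1S,3S)-5-bromo-6,8-dimethoxy-1,3-dimethyl-2-(4-methylbenzenesulfonyl)-1,2,3,4-tetrahydroisoquinoline F7.
- Iodide 7 is converted (n-BuLi, B(OMe)3, aq acid) into (4,5-dimethoxy-2-methylnaphthalen-1-yl)boronic acid F8.
- F7 and F8 are joined with Pd(OAc)2/SPhos and K3PO4 in toluene/H2O at 100 °C to give 24.

**Step 7.** Displacement at a secondary carbon by a hindered, weakly acidic sulfonamide may be slow. The activated lactate would then be consumed by the hydrazide or by elimination to acrylate.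

The fallback sets out from 11 and 12 and comes back at 13. It replaces the redox condensation by a plain SN2 alkylation with an isolated electrophile.
- 12 is converted with Tf2O/2,6-lutidine (CH2Cl2, −78 to 0 °C) into methyl (2R)-2-{[(trifluoromethyl)sulfonyl]oxy}propanoate F9.
- The sodium salt of 11 (NaH, 1 equiv, THF/DMF) displaces the triflate at −20 °C with inversion to give 13.

**Step 12** (together with step 11).
- Deprotonation at C1–H or C4–H2 may compete, with allene formation and loss of the C1 configuration.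
- tert-Butoxide may attack at sulfur, which returns the ketone.
- The methyl ynol ether may hydrolyse during isolation.

The fallback sets out from 7 and 11 and comes back at 24. It obtains the alkynyl oxygen by oxidation of an acetylide and carries it as a robust silyl ynol ether.
- Sonogashira coupling of 7 with 11 gives N-[(2S)-5-(4,5-dimethoxy-2-methylnaphthalen-1-yl)pent-4-yn-2-yl]-4-methylbenzenesulfonamide F10.
- Mitsunobu reaction with commercial (R)-but-3-yn-2-ol (inversion) gives N-[(2S)-but-3-yn-2-yl]-N-[(2S)-5-(4,5-dimethoxy-2-methylnaphthalen-1-yl)pent-4-yn-2-yl]-4-methylbenzenesulfonamide F11.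
- Lithiation (n-BuLi, −78 °C), oxidation with LiOOt-Bu and O-silylation with i-Pr3SiOTf give N-[(2S)-5-(4,5-dimethoxy-2-methylnaphthalen-1-yl)pent-4-yn-2-yl]-4-methyl-N-{(2S)-4-[tri(propan-2-yl)silyloxy]but-3-yn-2-yl}benzenesulfonamide F12.
- Cycloaddition with 23 under the conditions of step 14 gives (1S,3S)-5-(4,5-dimethoxy-2-methylnaphthalen-1-yl)-6-methoxy-1,3-dimethyl-2-(4-methylbenzenesulfonyl)-8-[tri(propan-2-yl)silyloxy]-1,2,3,4-tetrahydroisoquinoline F13.
- Bu4NF gives (1S,3S)-5-(4,5-dimethoxy-2-methylnaphthalen-1-yl)-6-methoxy-1,3-dimethyl-2-(4-methylbenzenesulfonyl)-1,2,3,4-tetrahydroisoquinolin-8-ol F14, and MeI/K2CO3 gives 24.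

**Further compounds**

F1 | step 14 | N-[(2S)-1-(3,5-dimethoxyphenyl)propan-2-yl]-4-methylbenzenesulfonamide | COc1cc(OC)cc(C[C@H](C)NS(=O)(=O)c2ccc(C)cc2)c1
F2 | step 14 | (2S)-1-(3,5-dimethoxyphenyl)propan-2-amine | COc1cc(OC)cc(C[C@H](C)N)c1
F3 | step 14 | N-[(2S)-1-(3,5-dimethoxyphenyl)propan-2-yl]acetamide | COc1cc(OC)cc(C[C@H](C)NC(C)=O)c1
F4 | step 14 | (3S)-6,8-dimethoxy-1,3-dimethyl-3,4-dihydroisoquinoline | COc1cc(OC)c2c(c1)C[C@H](C)N=C2C
F5 | step 14 | (1S,3S)-6,8-dimethoxy-1,3-dimethyl-1,2,3,4-tetrahydroisoquinoline | COc1cc(OC)c2c(c1)C[C@H](C)N[C@H]2C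
F6 | step 14 | (1S,3S)-6,8-dimethoxy-1,3-dimethyl-2-(4-methylbenzenesulfonyl)-1,2,3,4-tetrahydroisoquinoline | COc1cc(OC)c2c(c1)C[C@H](C)N(S(=O)(=O)c1ccc(C)cc1)[C@H]2C
F7 | step 14 | (1S,3S)-5-bromo-6,8-dimethoxy-1,3-dimethyl-2-(4-methylbenzenesulfonyl)-1,2,3,4-tetrahydroisoquinoline | COc1cc(OC)c2c(c1Br)C[C@H](C)N(S(=O)(=O)c1ccc(C)cc1)[C@H]2C
F8 | step 14 | (4,5-dimethoxy-2-methylnaphthalen-1-yl)boronic acid | Cc1cc(OC)c2c(OC)cccc2c1B(O)O
F9 | step 7 | methyl (2R)-2-{[(trifluoromethyl)sulfonyl]oxy}propanoate | C[C@@H](OS(=O)(=O)C(F)(F)F)C(=O)OC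
F10 | step 12 | N-[(2S)-5-(4,5-dimethoxy-2-methylnaphthalen-1-yl)pent-4-yn-2-yl]-4-methylbenzenesulfonamide | Cc1cc(OC)c2c(OC)cccc2c1C#CC[C@H](C)NS(=O)(=O)c1ccc(C)cc1
F11 | step 12 | N-[(2S)-but-3-yn-2-yl]-N-[(2S)-5-(4,5-dimethoxy-2-methylnaphthalen-1-yl)pent-4-yn-2-yl]-4-methylbenzenesulfonamide | Cc1cc(OC)c2c(OC)cccc2c1C#CC[C@H](C)N(S(=O)(=O)c1ccc(C)cc1)[C@H](C#C)C
F12 | step 12 | N-[(2S)-5-(4,5-dimethoxy-2-methylnaphthalen-1-yl)pent-4-yn-2-yl]-4-methyl-N-{(2S)-4-[tri(propan-2-yl)silyloxy]but-3-yn-2-yl}benzenesulfonamide | Cc1cc(OC)c2c(OC)cccc2c1C#CC[C@H](C)N(S(=O)(=O)c1ccc(C)cc1)[C@H](C#CO[Si](C(C)C)(C(C)C)C(C)C)C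
F13 | step 12 | (1S,3S)-5-(4,5-dimethoxy-2-methylnaphthalen-1-yl)-6-methoxy-1,3-dimethyl-2-(4-methylbenzenesulfonyl)-8-[tri(propan-2-yl)silyloxy]-1,2,3,4-tetrahydroisoquinoline | COc1cc(O[Si](C(C)C)(C(C)C)C(C)C)c2c(c1-c1c(C)cc(OC)c3c(OC)cccc13)C[C@H](C)N(S(=O)(=O)c1ccc(C)cc1)[C@H]2C
F14 | step 12 | (1S,3S)-5-(4,5-dimethoxy-2-methylnaphthalen-1-yl)-6-methoxy-1,3-dimethyl-2-(4-methylbenzenesulfonyl)-1,2,3,4-tetrahydroisoquinolin-8-ol | COc1cc(O)c2c(c1-c1c(C)cc(OC)c3c(OC)cccc13)C[C@H](C)N(S(=O)(=O)c1ccc(C)cc1)[C@H]2C
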